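**Retrosynthetic overview**

- The route rests on C4 of the tetralone (ring B). It is a diarylmethine CH bonded to C4a of the catechol ring A, to C1' of the naphthalene and to the C3 methylene, and C1 can sit on C8a as a benzoate ester from the start.
- C1–C2 is disconnected last (Dieckmann closure of ring B, then loss of the extra ester carbon). C2–C3 and C4–C1' are disconnected together as one nickel-catalysed three-component alkyl-arylation of a 6-vinylbenzoate with tert-butyl bromoacetate and a 1-iodonaphthalene.
- The styrene comes from 2,3-dihydroxybenzaldehyde. Bromination is done at the aldehyde stage, where para-attack relative to the 3-alkoxy group (C6) is established, and is followed by oxidation, esterification and vinylation. The iodide comes from 5-methoxy-1-naphthol by para-iodination and benzylation.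
- Ring order: ring A and the naphthalene are bought. Ring B is the only ring formed (step 9), after the C4 stereocentre is set (step 8).

Key step: step 8

Assumption: the sense of induction of the nickel–bis(imidazoline) catalyst is not predicted here; the ligand antipode that leads to (R)-11 is to be found in a trial run and then used. L* = that enantiomer of C2-symmetric 1,1'-bis(3,5-di-tert-butylphenyl)-4,4'-diisopropyl-4,4',5,5'-tetrahydro-1H,1'H-2,2'-biimidazole. Tetralone atoms are numbered C1–C8a, naphthalene atoms are primed.

**Route**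

Step 1
Reactants: 1 2,3-dihydroxybenzaldehyde
Product: 2 2,3-bis(benzyloxy)benzaldehyde
Conditions: BnBr (2.4 equiv), K2CO3 (3 equiv), DMF, 60 °C
Reagents that add atoms: benzyl bromide, BrCc1ccccc1
Why: Williamson ether synthesis; both phenoxides are alkylated by SN2 on the benzylic bromide, excess base and warming bringing the hydrogen-bonded 2-OH to reaction.

Step 2
Reactants: 2 2,3-bis(benzyloxy)benzaldehyde
Product: 3 2,3-bis(benzyloxy)-6-bromobenzaldehyde
Conditions: NBS (1.05 equiv), DMF, rt, dark
Reagents that add atoms: N-bromosuccinimide, O=C1CCC(=O)N1Br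
Why: Electrophilic aromatic bromination; the 2-benzyloxy group is twisted out of conjugation by its two neighbours, so the in-plane 3-benzyloxy group should direct to its para position C6, as is established for 2,3-dialkoxybenzaldehydes.

Step 3
Reactants: 3 2,3-bis(benzyloxy)-6-bromobenzaldehyde
Product: 4 2,3-bis(benzyloxy)-6-bromobenzoic acid
Conditions: NaClO2, NaH2PO4, 2-methyl-2-butene, t-BuOH/THF/H2O, 0 °C → rt
Reagents that add atoms: sodium chlorite, [Na+].[O-]Cl=O
Why: Pinnick oxidation; chlorous acid oxidises the hindered aldehyde and the alkene scavenges hypochlorous acid, so the electron-rich ring and the benzyl ethers should not be chlorinated.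

Step 4
Reactants: 4 2,3-bis(benzyloxy)-6-bromobenzoic acid
Product: 5 methyl 2,3-bis(benzyloxy)-6-bromobenzoate
Conditions: MeI, K2CO3, DMF, rt
Reagents that add atoms: iodomethane, CI
Why: Carboxylate O-alkylation (SN2 on iodomethane) is insensitive to the two ortho substituents that would slow a Fischer esterification.

Step 5
Reactants: 5 methyl 2,3-bis(benzyloxy)-6-bromobenzoate
Product: 6 methyl 2,3-bis(benzyloxy)-6-vinylbenzoate
Conditions: CH2=CHBpin (1.5 equiv), Pd(dppf)Cl2 (5 mol %), K2CO3 (3 equiv), dioxane/H2O (5:1), 85 °C
Reagents that add atoms: 4,4,5,5-tetramethyl-2-vinyl-1,3,2-dioxaborolane, C=CB1OC(C)(C)C(C)(C)O1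
Why: Suzuki–Miyaura coupling; oxidative addition into the aryl bromide is helped by the ortho ester, and the hindered methyl ester should survive aqueous carbonate.

Step 6
Reactants: 7 5-methoxynaphthalen-1-ol
Product: 8 4-iodo-5-methoxynaphthalen-1-ol
Conditions: NIS (1.0 equiv), MeCN, −20 → 0 °C, dark
Reagents that add atoms: N-iodosuccinimide, O=C1CCC(=O)N1I
Why: Electrophilic aromatic iodination; the free hydroxyl is the strongest donor and in a polar aprotic solvent should direct the halonium source to its para (alpha) position C4, as N-halosuccinimides do with 1-naphthols and 1,5-dialkoxynaphthalenes; any 2-iodo isomer would be removed here.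

Step 7
Reactants: 8 4-iodo-5-methoxynaphthalen-1-ol
Product: 9 1-(benzyloxy)-4-iodo-5-methoxynaphthalene
Conditions: BnBr (1.2 equiv), K2CO3, DMF, rt, dark
Reagents that add atoms: benzyl bromide, BrCc1ccccc1
Why: Williamson etherification of the naphthoxide; the aryl iodide is inert to carbonate and SN2 conditions, and capping the naphthol removes its sensitivity to oxidation.

Step 8
Reactants: 6 methyl 2,3-bis(benzyloxy)-6-vinylbenzoate (1.0 equiv); 9 1-(benzyloxy)-4-iodo-5-methoxynaphthalene (1.3 equiv); 10 tert-butyl bromoacetate (2.0 equiv)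
Product: 11 tert-butyl (4R)-4-[3,4-bis(benzyloxy)-2-(methoxycarbonyl)phenyl]-4-[4-(benzyloxy)-8-methoxynaphthalen-1-yl]butanoate
Conditions: NiBr2(dme) (10 mol %), L* (12 mol %), Mn powder (3 equiv), DMA/THF (1:1), 5 °C; 10 added slowly
Reagents that add atoms: none
Why: Zerovalent nickel carrying the chiral bis(imidazoline) inserts into the C–I bond of 9, while low-valent nickel abstracts bromine from 10 to release the electrophilic radical •CH2CO2tBu, which adds to the unsubstituted CH2 terminus of styrene 6 (bond C2–C3) and leaves a benzylic radical at C4. This radical is captured by the naphthylnickel complex and reductive elimination from trivalent nickel forms the C4–C1' bond, Mn returning nickel to its low-valent state. The closest known reaction type is the nickel-catalysed enantioselective reductive three-component alkyl-arylation of vinylarenes with alkyl halides and aryl halides, which gives 1,1-diarylalkanes. No ring is closed in this step. The C4 stereocentre is set under catalyst control, the chiral ligand on nickel deciding which face of the planar benzylic radical is arylated in the capture and reductive elimination sequence. The step needs terminal regioselectivity (secured by formation of the stabilised benzylic radical), three-component over direct aryl–alkyl coupling (secured by the polarity match between the ester radical and the alkoxy-substituted styrene, a high styrene concentration and slow addition of 10) and oxidative addition of the aryl halide ahead of the alkyl bromide (secured by using the iodide).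

Step 9
Reactants: 11 tert-butyl (4R)-4-[3,4-bis(benzyloxy)-2-(methoxycarbonyl)phenyl]-4-[4-(benzyloxy)-8-methoxynaphthalen-1-yl]butanoate
Product: 12 tert-butyl (4R)-7,8-bis(benzyloxy)-4-[4-(benzyloxy)-8-methoxynaphthalen-1-yl]-1-oxo-1,2,3,4-tetrahydronaphthalene-2-carboxylate (C2 epimers and enol form)
Conditions: LiN(SiMe3)2 (2.2 equiv), THF, −78 → −20 °C; AcOH, −78 °C
Reagents that add atoms: none
Why: Dieckmann condensation; the only enolisable ester (C2) is deprotonated and attacks the aryl methyl ester in a 6-exo-trig closure (bond C1–C2), the product being held as its lithium β-keto ester enolate, while the hindered tertiary C4–H should be out of reach of this weak amide base at low temperature, so the stereocentre is kept.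

Step 10
Reactants: 12 tert-butyl (4R)-7,8-bis(benzyloxy)-4-[4-(benzyloxy)-8-methoxynaphthalen-1-yl]-1-oxo-1,2,3,4-tetrahydronaphthalene-2-carboxylate
Product: 14 (4R)-7,8-bis(benzyloxy)-4-[4-(benzyloxy)-8-methoxynaphthalen-1-yl]-3,4-dihydronaphthalen-1(2H)-one, via β-keto acid 13 (not isolated)
Conditions: TsOH·H2O (0.2 equiv), toluene, 80 °C
Reagents that add atoms: none
Why: Acid-catalysed E1 cleavage of the tert-butyl ester (isobutene leaves the hot solution, which limits tert-butylation of the electron-rich naphthalene) gives the β-keto acid, which decarboxylates through the six-membered cyclic transition state; aryl benzyl ethers tolerate catalytic sulfonic acid and C4 is not alpha to a carbonyl.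

Step 11
Reactants: 14 (4R)-7,8-bis(benzyloxy)-4-[4-(benzyloxy)-8-methoxynaphthalen-1-yl]-3,4-dihydronaphthalen-1(2H)-one
Product: 15 (4R)-7,8-dihydroxy-4-(4-hydroxy-8-methoxynaphthalen-1-yl)-3,4-dihydronaphthalen-1(2H)-one
Conditions: H2 (1 atm), Pd/C (10 %), EtOAc/MeOH, rt; work-up under argon
Reagents that add atoms: none
Why: Hydrogenolysis of the three aryl benzyl ethers over palladium on carbon; the aryl ketone on an electron-rich ring is reduced far more slowly, the methyl ether and the C4–C bonds are inert, and the reaction is stopped after three equivalents of hydrogen.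

**Compound list**

1 | 2,3-dihydroxybenzaldehyde | O=Cc1cccc(O)c1O | starting material
2 | 2,3-bis(benzyloxy)benzaldehyde | O=Cc1cccc(OCc2ccccc2)c1OCc1ccccc1 | intermediate
3 | 2,3-bis(benzyloxy)-6-bromobenzaldehyde | O=Cc1c(Br)ccc(OCc2ccccc2)c1OCc1ccccc1 | intermediate
4 | 2,3-bis(benzyloxy)-6-bromobenzoic acid | OC(=O)c1c(Br)ccc(OCc2ccccc2)c1OCc1ccccc1 | intermediate
5 | methyl 2,3-bis(benzyloxy)-6-bromobenzoate | COC(=O)c1c(Br)ccc(OCc2ccccc2)c1OCc1ccccc1 | intermediate
6 | methyl 2,3-bis(benzyloxy)-6-vinylbenzoate | COC(=O)c1c(C=C)ccc(OCc2ccccc2)c1OCc1ccccc1 | intermediate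
7 | 5-methoxynaphthalen-1-ol | COc1cccc2c(O)cccc12 | starting material
8 | 4-iodo-5-methoxynaphthalen-1-ol | COc1cccc2c(O)ccc(I)c12 | intermediate
9 | 1-(benzyloxy)-4-iodo-5-methoxynaphthalene | COc1cccc2c(OCc3ccccc3)ccc(I)c12 | intermediate
10 | tert-butyl bromoacetate | CC(C)(C)OC(=O)CBr | starting material
11 | tert-butyl (4R)-4-[3,4-bis(benzyloxy)-2-(methoxycarbonyl)phenyl]-4-[4-(benzyloxy)-8-methoxynaphthalen-1-yl]butanoate | COc1cccc2c(OCc3ccccc3)ccc([C@H](c3ccc(OCc4ccccc4)c(OCc4ccccc4)c3C(=O)OC)CCC(=O)OC(C)(C)C)c12 | intermediate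
12 | tert-butyl (4R)-7,8-bis(benzyloxy)-4-[4-(benzyloxy)-8-methoxynaphthalen-1-yl]-1-oxo-1,2,3,4-tetrahydronaphthalene-2-carboxylate (C2 unassigned) | COc1cccc2c(OCc3ccccc3)ccc([C@H]3CC(C(=O)OC(C)(C)C)C(=O)c4c3ccc(OCc3ccccc3)c4OCc3ccccc3)c12 | intermediate
13 | (4R)-7,8-bis(benzyloxy)-4-[4-(benzyloxy)-8-methoxynaphthalen-1-yl]-1-oxo-1,2,3,4-tetrahydronaphthalene-2-carboxylic acid (C2 unassigned, not isolated) | COc1cccc2c(OCc3ccccc3)ccc([C@H]3CC(C(=O)O)C(=O)c4c3ccc(OCc3ccccc3)c4OCc3ccccc3)c12 | intermediate
14 | (4R)-7,8-bis(benzyloxy)-4-[4-(benzyloxy)-8-methoxynaphthalen-1-yl]-3,4-dihydronaphthalen-1(2H)-one | COc1cccc2c(OCc3ccccc3)ccc([C@H]3CCC(=O)c4c3ccc(OCc3ccccc3)c4OCc3ccccc3)c12 | intermediate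
15 | (4R)-7,8-dihydroxy-4-(4-hydroxy-8-methoxynaphthalen-1-yl)-3,4-dihydronaphthalen-1(2H)-one | COc1cccc2c(O)ccc([C@H]3CCC(=O)c4c3ccc(O)c4O)c12 | target

**Step count**

Total: 11 steps. Longest linear sequence: 9 steps (steps 1–5 and 8–11, from 1).

**Steps most likely to fail**

Step 8. Capture of the crowded C4 benzylic radical (ortho ester) by the peri-methoxy naphthylnickel species may be slow. Direct coupling of the ester radical with arylnickel, radical dimerisation or reduction of the aryl iodide could then take over, and facial discrimination at so congested a centre may be poor.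
The fallback sets out from 6, 9 and 10 and comes back at 11. It separates radical addition from arylation.
A Kharasch-type atom-transfer radical addition of 10 to 6 under photoredox conditions (Ir(ppy)3, LiBr, DMF, blue light) should give racemic tert-butyl 4-[3,4-bis(benzyloxy)-2-(methoxycarbonyl)phenyl]-4-bromobutanoate F1.
Zinc insertion into 9 (Zn dust, LiCl, THF, 40 °C) should give [4-(benzyloxy)-8-methoxynaphthalen-1-yl]zinc iodide F2.
An enantioconvergent nickel-catalysed Negishi arylation of the racemic benzylic bromide (NiBr2(diglyme), chiral bis(oxazoline), LiI, CH2Cl2/THF, −45 °C) would then join the two to give 11. This is a known way to 4,4-diarylbutanoates that serve as 4-aryl-1-tetralone precursors.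

Step 9. The base may also remove the C4 hydrogen, which is doubly benzylic and lateral to the benzoate; this would erode the enantiomeric purity. Attack on the doubly ortho-flanked methyl ester may also be slow.
The fallback sets out from 11 and comes back at 14. It replaces the amide base by soft enolisation, which only touches a C–H alpha to a titanium-bound carbonyl.
TsOH (cat.) in toluene at 60 °C or TFA/CH2Cl2 at 0 °C removes the tert-butyl group to give (4R)-4-[3,4-bis(benzyloxy)-2-(methoxycarbonyl)phenyl]-4-[4-(benzyloxy)-8-methoxynaphthalen-1-yl]butanoic acid F3.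
MeI/K2CO3 in DMF gives methyl (4R)-4-[3,4-bis(benzyloxy)-2-(methoxycarbonyl)phenyl]-4-[4-(benzyloxy)-8-methoxynaphthalen-1-yl]butanoate F4.
A titanium-mediated Dieckmann closure (TiCl4, Bu3N, cat. Me3SiOTf, CH2Cl2, −78 → 0 °C) should give methyl (4R)-7,8-bis(benzyloxy)-4-[4-(benzyloxy)-8-methoxynaphthalen-1-yl]-1-oxo-1,2,3,4-tetrahydronaphthalene-2-carboxylate F5.
Krapcho demethoxycarbonylation (LiCl, wet DMSO, 130 °C) then returns 14.

Step 6. Ortho-iodination at C2 may compete with the wanted para attack, which is peri to the methoxy group, and the electron-rich iodonaphthol may be oxidised to the quinone.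
The fallback sets out from 7 and comes back at 9. It introduces the halogen as bromine, for which para selectivity on 1-naphthols in acetonitrile is best founded, and exchanges it after protection.
NBS in MeCN at 0 °C should give 4-bromo-5-methoxynaphthalen-1-ol F6.
BnBr/K2CO3 in DMF gives 1-(benzyloxy)-4-bromo-5-methoxynaphthalene F7.
Bromine–lithium exchange (n-BuLi, THF, −78 °C) gives [4-(benzyloxy)-8-methoxynaphthalen-1-yl]lithium F8, which is quenched with I2 to give 9.

**Further compounds**

F1 | step 8 | tert-butyl 4-[3,4-bis(benzyloxy)-2-(methoxycarbonyl)phenyl]-4-bromobutanoate (racemic) | COC(=O)c1c(C(Br)CCC(=O)OC(C)(C)C)ccc(OCc2ccccc2)c1OCc1ccccc1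
F2 | step 8 | [4-(benzyloxy)-8-methoxynaphthalen-1-yl]zinc iodide | COc1cccc2c(OCc3ccccc3)ccc([Zn]I)c12
F3 | step 9 | (4R)-4-[3,4-bis(benzyloxy)-2-(methoxycarbonyl)phenyl]-4-[4-(benzyloxy)-8-methoxynaphthalen-1-yl]butanoic acid | COc1cccc2c(OCc3ccccc3)ccc([C@H](c3ccc(OCc4ccccc4)c(OCc4ccccc4)c3C(=O)OC)CCC(=O)O)c12
F4 | step 9 | methyl (4R)-4-[3,4-bis(benzyloxy)-2-(methoxycarbonyl)phenyl]-4-[4-(benzyloxy)-8-methoxynaphthalen-1-yl]butanoate | COc1cccc2c(OCc3ccccc3)ccc([C@H](c3ccc(OCc4ccccc4)c(OCc4ccccc4)c3C(=O)OC)CCC(=O)OC)c12
F5 | step 9 | methyl (4R)-7,8-bis(benzyloxy)-4-[4-(benzyloxy)-8-methoxynaphthalen-1-yl]-1-oxo-1,2,3,4-tetrahydronaphthalene-2-carboxylate (C2 unassigned) | COc1cccc2c(OCc3ccccc3)ccc([C@H]3CC(C(=O)OC)C(=O)c4c3ccc(OCc3ccccc3)c4OCc3ccccc3)c12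
F6 | step 6 | 4-bromo-5-methoxynaphthalen-1-ol | COc1cccc2c(O)ccc(Br)c12
F7 | step 6 | 1-(benzyloxy)-4-bromo-5-methoxynaphthalene | COc1cccc2c(OCc3ccccc3)ccc(Br)c12
F8 | step 6 | [4-(benzyloxy)-8-methoxynaphthalen-1-yl]lithium | COc1cccc2c(OCc3ccccc3)ccc([Li])c12
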